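**Assumption:** The target has no stereocentre, so the "single enantiomer" is simply the achiral compound drawn; the only stereo-element on the way is the E double bond of chalcone 6. Compound 1 is taken as a catalogue chemical.

## Retrosynthetic overview

1. Target 12 ⇐ 5-O-prenylflavone 9 by a para-Claisen–Cope relay of the prenyl unit from O5 to C8, which also frees the 5-OH.
2. 9 ⇐ chalcone 6 by closing the O1–C2 bond (key C–O bond, proposed tandem oxa-Michael/dehydrobromination); ring C is the only ring built.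
3. 6 ⇐ O-prenyl acetophenone 3 + aldehyde 4 (Claisen–Schmidt); rings A and B are bought.
4. 3 ⇐ symmetric acetophenone 1 + prenyl bromide 2; the ether blocks one of two equivalent phenols, so ring closure can only give the 5-O-prenyl/8-H pattern.

## Route

Step 1
Reactants: 1 1-(2,6-dihydroxy-4-methoxyphenyl)ethanone; 2 prenyl bromide (1-bromo-3-methylbut-2-ene)
Product: 3 1-[2-hydroxy-4-methoxy-6-(3-methylbut-2-enyloxy)phenyl]ethanone
Conditions: K2CO3 (1.2 equiv), acetone, reflux, 8 h
Reagents that add atoms: none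
Why: Williamson ether synthesis on a symmetric diol, so either phenol gives the same ether, and the second phenol is then locked in a hydrogen bond to the ketone and is not alkylated under these mild conditions.

Step 2
Reactants: 3 1-[2-hydroxy-4-methoxy-6-(3-methylbut-2-enyloxy)phenyl]ethanone; 4 4-hydroxy-2-methoxybenzaldehyde
Product: 6 (E)-3-(4-hydroxy-2-methoxyphenyl)-1-[2-hydroxy-4-methoxy-6-(3-methylbut-2-enyloxy)phenyl]prop-2-en-1-one, via aldol adduct 5 (not isolated)
Conditions: KOH (50% aq, 12 equiv), EtOH, 0 °C → rt, 48 h; then 1 M HCl to pH 5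
Reagents that add atoms: none
Why: Claisen–Schmidt aldol condensation in which the methyl ketone enolate adds to the aldehyde and the aldol 5 loses water by E1cB to the thermodynamically favoured E enone, the prenyl ether being inert to hydroxide.

Step 3
Reactants: 6 (E)-3-(4-hydroxy-2-methoxyphenyl)-1-[2-hydroxy-4-methoxy-6-(3-methylbut-2-enyloxy)phenyl]prop-2-en-1-one
Product: 9 2-(4-hydroxy-2-methoxyphenyl)-7-methoxy-5-(3-methylbut-2-enyloxy)-4H-chromen-4-one, via flavanone 7 (not isolated), via 3-bromoflavanone 8 (not isolated)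
Conditions: DBU (3.5 equiv), BrCCl3 (1.15 equiv, slow addition), MeCN, 0 °C → rt, dark, N2
Reagents that add atoms: none
Why: Proposed new method: DBU gives the 2'-phenoxide, whose reversible 6-endo oxa-Michael addition forms the O1–C2 bond and flavanone 7 as its enolate; halophilic attack of that enolate on BrCCl3 gives 3-bromoflavanone 8 and CHCl3, and DBU-mediated E2 loss of HBr then gives the 4-pyranone irreversibly, pulling the unfavourable oxa-Michael equilibrium forward. The design uses no electrophilic halonium, quinone or iodine oxidant, so the prenyl ether and the free phenol should survive, and the aprotic medium closes the alkoxide-assisted aurone pathway. The closest known reactions are the BrCCl3/DBU dehydrogenation of oxazolines to oxazoles and the base dehydrobromination of preformed 3-bromoflavanones; the one-flask cyclisation–dehydrogenation of a 2'-hydroxychalcone with this reagent pair is, to my knowledge, not described.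

Step 4
Reactants: 9 2-(4-hydroxy-2-methoxyphenyl)-7-methoxy-5-(3-methylbut-2-enyloxy)-4H-chromen-4-one
Product: 12 target, via ortho-dienone 10 (not isolated), via para-dienone 11 (not isolated)
Conditions: Eu(fod)3 (10 mol %), NaHCO3 (1 equiv), PhCl, 85 °C, 24 h
Reagents that add atoms: none
Why: Lewis-acid-catalysed para-Claisen–Cope rearrangement in which the trivalent europium chelate bound at O4/O5 promotes the [3,3] shift to C6 (the only open ortho site, giving dienone 10), a second [3,3] Cope shift carries the unit to C8 as a linear prenyl group (dienone 11), and enolisation restores ring A with the chelated 5-OH; no stereocentre remains.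

## Compound list

1 | 1-(2,6-dihydroxy-4-methoxyphenyl)ethanone | CC(=O)c1c(O)cc(OC)cc1O | starting material
2 | prenyl bromide (1-bromo-3-methylbut-2-ene) | CC(C)=CCBr | starting material
3 | 1-[2-hydroxy-4-methoxy-6-(3-methylbut-2-enyloxy)phenyl]ethanone | CC(=O)c1c(O)cc(OC)cc1OCC=C(C)C | intermediate
4 | 4-hydroxy-2-methoxybenzaldehyde | COc1cc(O)ccc1C=O | starting material
5 | 3-hydroxy-3-(4-hydroxy-2-methoxyphenyl)-1-[2-hydroxy-4-methoxy-6-(3-methylbut-2-enyloxy)phenyl]propan-1-one (racemic aldol adduct) | COc1cc(O)ccc1C(O)CC(=O)c1c(O)cc(OC)cc1OCC=C(C)C | intermediate (not isolated)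
6 | (E)-3-(4-hydroxy-2-methoxyphenyl)-1-[2-hydroxy-4-methoxy-6-(3-methylbut-2-enyloxy)phenyl]prop-2-en-1-one | COc1cc(O)ccc1/C=C/C(=O)c1c(O)cc(OC)cc1OCC=C(C)C | intermediate
7 | 2-(4-hydroxy-2-methoxyphenyl)-7-methoxy-5-(3-methylbut-2-enyloxy)chroman-4-one (racemic; present as its enolate in step 3) | COc1cc(O)ccc1C1CC(=O)c2c(OCC=C(C)C)cc(OC)cc2O1 | intermediate (not isolated)
8 | 3-bromo-2-(4-hydroxy-2-methoxyphenyl)-7-methoxy-5-(3-methylbut-2-enyloxy)chroman-4-one (racemic, mixture of diastereomers) | COc1cc(O)ccc1C1Oc2cc(OC)cc(OCC=C(C)C)c2C(=O)C1Br | intermediate (not isolated)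
9 | 2-(4-hydroxy-2-methoxyphenyl)-7-methoxy-5-(3-methylbut-2-enyloxy)-4H-chromen-4-one | COc1cc(O)ccc1-c1cc(=O)c2c(OCC=C(C)C)cc(OC)cc2o1 | intermediate
10 | 2-(4-hydroxy-2-methoxyphenyl)-7-methoxy-6-(2-methylbut-3-en-2-yl)-6H-chromene-4,5-dione (racemic ortho-dienone) | COc1cc(O)ccc1C1=CC(=O)C2=C(O1)C=C(OC)C(C(C)(C)C=C)C2=O | intermediate (not isolated)
11 | 2-(4-hydroxy-2-methoxyphenyl)-7-methoxy-8-(3-methylbut-2-enyl)-8H-chromene-4,5-dione (racemic para-dienone) | COc1cc(O)ccc1C1=CC(=O)C2=C(O1)C(CC=C(C)C)C(OC)=CC2=O | intermediate (not isolated)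
12 | 5-hydroxy-2-(4-hydroxy-2-methoxyphenyl)-7-methoxy-8-(3-methylbut-2-enyl)-4H-chromen-4-one (achiral) | COc1cc(O)ccc1-c1cc(=O)c2c(O)cc(OC)c(CC=C(C)C)c2o1 | target

## Step count

Total steps: 4. Longest linear sequence: 4 (1 → 3 → 6 → 9 → 12).

## Steps most likely to fail, with fallbacks

**Step 3 (proposed new ring closure).** Risks are competing C-bromination of the phenoxide rings, over-bromination at C3, and slow oxa-Michael addition of the doubly deprotonated chalcone. The fallback uses only known chemistry and closes ring C before any prenyl ether is present, so the classical iodine oxidation can be used. It sets out from 1 and 4. Claisen–Schmidt condensation (KOH, EtOH) gives (E)-1-(2,6-dihydroxy-4-methoxyphenyl)-3-(4-hydroxy-2-methoxyphenyl)prop-2-en-1-one F5. Oxidative cyclisation (cat. I2, DMSO, 130 °C) gives 5-hydroxy-2-(4-hydroxy-2-methoxyphenyl)-7-methoxy-4H-chromen-4-one F6; ring A is symmetric, so no regiochemical question arises. Silylation of the non-chelated phenol (TIPSCl, imidazole, DMF, rt) gives 5-hydroxy-7-methoxy-2-[2-methoxy-4-(triisopropylsilyloxy)phenyl]-4H-chromen-4-one F7. Mitsunobu etherification of the chelated 5-OH (3-methylbut-2-en-1-ol, PPh3, DIAD, THF) gives 7-methoxy-2-[2-methoxy-4-(triisopropylsilyloxy)phenyl]-5-(3-methylbut-2-enyloxy)-4H-chromen-4-one F8. Bu4NF in THF at 0 °C removes the silyl group and the route is rejoined at 9.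

**Step 4 (para-Claisen–Cope on the flavone).** Risks are arrest at the ortho stage (the 6-(1,1-dimethylallyl) isomer), loss of the prenyl group to give the 5-hydroxyflavone, and sequestration of the catalyst by the free phenol. The fallback moves the rearrangement to the flavanone oxidation level, where this relay is best precedented, and dehydrogenates last. It sets out from 6. NaOAc in refluxing EtOH closes the chalcone to the racemic flavanone 7, this time isolated. Eu(fod)3 with NaHCO3 in PhCl at 85 °C gives racemic 5-hydroxy-2-(4-hydroxy-2-methoxyphenyl)-7-methoxy-8-(3-methylbut-2-enyl)chroman-4-one F9. Dehydrogenation with cat. I2 in DMSO at 120 °C removes the C2 stereocentre and the route is rejoined at 12; the C-prenyl group has no neighbouring phenol to cyclise onto.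

**Step 2 (Claisen–Schmidt with a free para-hydroxybenzaldehyde).** The aldehyde is deactivated as its phenoxide, so conversion may be slow or low. Partial closure of 6 to flavanone 7 on acidification is harmless, because both enter step 3 through the same enolate. The fallback masks the phenol and unmasks it only at the end. It sets out from 4. MOMCl with i-Pr2NEt in CH2Cl2 gives 2-methoxy-4-(methoxymethoxy)benzaldehyde F1. Condensation with 3 under the step 2 conditions gives (E)-1-[2-hydroxy-4-methoxy-6-(3-methylbut-2-enyloxy)phenyl]-3-[2-methoxy-4-(methoxymethoxy)phenyl]prop-2-en-1-one F2. The step 3 conditions give 7-methoxy-2-[2-methoxy-4-(methoxymethoxy)phenyl]-5-(3-methylbut-2-enyloxy)-4H-chromen-4-one F3. The step 4 conditions give 5-hydroxy-7-methoxy-2-[2-methoxy-4-(methoxymethoxy)phenyl]-8-(3-methylbut-2-enyl)-4H-chromen-4-one F4. Dilute HCl in MeOH at 40 °C removes the acetal and the route is rejoined at 12; the acetal is removed only after the acid-labile aryl prenyl ether has been converted to the C-prenyl group.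

## Further compounds

F1 | step 2 | 2-methoxy-4-(methoxymethoxy)benzaldehyde | COCOc1ccc(C=O)c(OC)c1
F2 | step 2 | (E)-1-[2-hydroxy-4-methoxy-6-(3-methylbut-2-enyloxy)phenyl]-3-[2-methoxy-4-(methoxymethoxy)phenyl]prop-2-en-1-one | COCOc1ccc(/C=C/C(=O)c2c(O)cc(OC)cc2OCC=C(C)C)c(OC)c1
F3 | step 2 | 7-methoxy-2-[2-methoxy-4-(methoxymethoxy)phenyl]-5-(3-methylbut-2-enyloxy)-4H-chromen-4-one | COCOc1ccc(-c2cc(=O)c3c(OCC=C(C)C)cc(OC)cc3o2)c(OC)c1
F4 | step 2 | 5-hydroxy-7-methoxy-2-[2-methoxy-4-(methoxymethoxy)phenyl]-8-(3-methylbut-2-enyl)-4H-chromen-4-one | COCOc1ccc(-c2cc(=O)c3c(O)cc(OC)c(CC=C(C)C)c3o2)c(OC)c1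
F5 | step 3 | (E)-1-(2,6-dihydroxy-4-methoxyphenyl)-3-(4-hydroxy-2-methoxyphenyl)prop-2-en-1-one | COc1cc(O)ccc1/C=C/C(=O)c1c(O)cc(OC)cc1O
F6 | step 3 | 5-hydroxy-2-(4-hydroxy-2-methoxyphenyl)-7-methoxy-4H-chromen-4-one | COc1cc(O)ccc1-c1cc(=O)c2c(O)cc(OC)cc2o1
F7 | step 3 | 5-hydroxy-7-methoxy-2-[2-methoxy-4-(triisopropylsilyloxy)phenyl]-4H-chromen-4-one | COc1cc(O[Si](C(C)C)(C(C)C)C(C)C)ccc1-c1cc(=O)c2c(O)cc(OC)cc2o1
F8 | step 3 | 7-methoxy-2-[2-methoxy-4-(triisopropylsilyloxy)phenyl]-5-(3-methylbut-2-enyloxy)-4H-chromen-4-one | COc1cc(O[Si](C(C)C)(C(C)C)C(C)C)ccc1-c1cc(=O)c2c(OCC=C(C)C)cc(OC)cc2o1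
F9 | step 4 | 5-hydroxy-2-(4-hydroxy-2-methoxyphenyl)-7-methoxy-8-(3-methylbut-2-enyl)chroman-4-one (racemic) | COc1cc(O)ccc1C1CC(=O)c2c(O)cc(OC)c(CC=C(C)C)c2O1
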